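**Plan**
- Retrosynthetic cuts, last bond first: C8–C1' (Friedel–Crafts-type Michael addition), O1–C8a of ring C (aryl bromide plus C2 carbinol), C3–C4 (aldol), and the formyl carbon–C4a bond.
- Enabling feature: in ring A the oxygens O5, O7 and O1 lie symmetrically about the axis through C6 (methyl) and C8a. A bromoarene with a mirror plane through C–CH3 and C–Br, formylated at either of its two equivalent CH positions, therefore carries bromine exactly at the future C8a and leaves C8 as the only free ring A carbon.
- Forward order: ring A is bought as the bromoarene; C4, C3 and C2 come from formylation and an acetophenone aldol; ring C closes by Pd-catalysed O1–C8a etherification; C4 is returned to the ketone and the benzyl groups removed; the isobutyl–syncarpyl arm is attached to C8 last.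
- Stereochemistry: C2 (R) comes from Noyori–Ikariya transfer hydrogenation and survives the C–O coupling because the carbinol C–O bond is never broken. C1' (S) comes from a chiral phosphoric acid-controlled Michael addition. C4 is carried as an epimer mixture and erased by oxidation.

Key step: step 7

Assumption: the syncarpyl unit is drawn as the enol tautomer of the target SMILES, for which C1' is S (syncarpyl C > C8 > CH2 > H); bromoarene 1 is taken as a catalogue compound.

Step 1
Reactants: 1 5-bromo-1,3-dimethoxy-2-methylbenzene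
Product: 2 5-bromo-2-methylbenzene-1,3-diol
Conditions: BBr3 (2.5 equiv), CH2Cl2, −78 °C → rt; then H2O
Reagents that add atoms: none
Why: Lewis-acid ether cleavage in which BBr3 complexes each methoxy oxygen and bromide removes the methyl group by SN2, the aryl bromide being inert and the two ethers equivalent.

Step 2
Reactants: 2 5-bromo-2-methylbenzene-1,3-diol
Product: 3 1,3-bis(benzyloxy)-5-bromo-2-methylbenzene
Conditions: BnBr (2.3 equiv), K2CO3 (2.5 equiv), DMF, 60 °C
Reagents that add atoms: benzyl bromide, BrCc1ccccc1
Why: Williamson ether synthesis on both phenoxides, benzyl being chosen because it can later be removed by neutral hydrogenolysis, which leaves the flavanone ring and its C2 centre intact.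

Step 3
Reactants: 3 1,3-bis(benzyloxy)-5-bromo-2-methylbenzene
Product: 5 2,4-bis(benzyloxy)-6-bromo-3-methylbenzaldehyde, via aryl iminium chloride 4 (not isolated)
Conditions: POCl3 (1.5 equiv), DMF, 0 → 70 °C; then H2O, rt
Reagents that add atoms: N,N-dimethylformamide, CN(C)C=O; water, O
Why: Vilsmeier–Haack formylation, in which the two free ring positions are equivalent by the mirror plane and each is ortho to one benzyloxy group and para to the other, so a single aldehyde with bromine ortho to the formyl group should form.

Step 4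
Reactants: 6 acetophenone; 5 2,4-bis(benzyloxy)-6-bromo-3-methylbenzaldehyde
Product: 8 (3RS)-3-[2,4-bis(benzyloxy)-6-bromo-3-methylphenyl]-3-hydroxy-1-phenylpropan-1-one, via acetophenone lithium enolate 7 (not isolated)
Conditions: LiN(iPr)2 (1.1 equiv), THF, −78 °C; then 5, −78 °C; AcOH quench at −78 °C
Reagents that add atoms: none
Why: Directed aldol addition of a preformed lithium enolate to a non-enolisable aldehyde, quenched cold to forestall retro-aldol reversal; the new carbinol is racemic, which is immaterial because this carbon becomes the C4 carbonyl.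

Step 5
Reactants: 8 (3RS)-3-[2,4-bis(benzyloxy)-6-bromo-3-methylphenyl]-3-hydroxy-1-phenylpropan-1-one
Product: 9 (3RS)-3-[2,4-bis(benzyloxy)-6-bromo-3-methylphenyl]-3-[(tert-butyldimethylsilyl)oxy]-1-phenylpropan-1-one
Conditions: TBSOTf (1.2 equiv), 2,6-lutidine (2 equiv), CH2Cl2, −78 → 0 °C
Reagents that add atoms: tert-butyldimethylsilyl trifluoromethanesulfonate, CC(C)(C)[Si](C)(C)OS(=O)(=O)C(F)(F)F
Why: Silyl triflate silylation of a hindered secondary alcohol, which blocks the future C4 oxygen against dehydration, retro-aldol cleavage and later coordination to palladium.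

Step 6
Reactants: 9 (3RS)-3-[2,4-bis(benzyloxy)-6-bromo-3-methylphenyl]-3-[(tert-butyldimethylsilyl)oxy]-1-phenylpropan-1-one
Product: 10 (1R,3RS)-3-[2,4-bis(benzyloxy)-6-bromo-3-methylphenyl]-3-[(tert-butyldimethylsilyl)oxy]-1-phenylpropan-1-ol
Conditions: RuCl[(R,R)-TsDPEN](p-cymene) (2 mol%), HCO2H/Et3N (5:2), CH2Cl2, rt
Reagents that add atoms: none
Why: Noyori–Ikariya asymmetric transfer hydrogenation of an aryl alkyl ketone, in which the (R,R)-diamine ruthenium hydride delivers hydrogen to the face that gives (R)-1-phenyl carbinols (as with acetophenone) under catalyst control, so both C3 epimers should carry the (1R) configuration.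

Step 7
Reactants: 10 (1R,3RS)-3-[2,4-bis(benzyloxy)-6-bromo-3-methylphenyl]-3-[(tert-butyldimethylsilyl)oxy]-1-phenylpropan-1-ol
Product: 11 (2R,4RS)-5,7-bis(benzyloxy)-4-[(tert-butyldimethylsilyl)oxy]-6-methyl-2-phenylchromane
Conditions: Pd(OAc)2 (5 mol%), rac-2-(di-tert-butylphosphino)-1,1'-binaphthyl (6 mol%), Cs2CO3 (1.5 equiv), toluene, 70 °C
Reagents that add atoms: none
Why: Palladium diacetate is reduced in situ to a zerovalent palladium–phosphine species that inserts into the C8a–Br bond; Cs2CO3 then deprotonates the bound carbinol to give a seven-membered aryl(alkoxo) chelate of divalent palladium, and C–O reductive elimination forms O1–C8a. The closest known reaction type is the Buchwald–Hartwig-type intramolecular etherification of aryl bromides with secondary alcohols to chromans. The six-membered pyran ring C closes by this reductive elimination, formally a 6-exo attack of the alkoxide oxygen on the aryl carbon. No stereocentre is created: the carbinol C–O bond is untouched, so (1R) passes with retention into (2R), and C4 stays an epimer mixture. The step needs chemoselectivity for reductive elimination over β-hydride elimination of the benzylic alkoxide, which the bulky electron-rich di-tert-butyl biaryl phosphine should secure, while the silyl ether keeps the C4 oxygen off the metal. Regiochemistry needs no control because bromine sits only at C8a, so only the 6-methyl, 8-unsubstituted flavan can form.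

Step 8
Reactants: 11 (2R,4RS)-5,7-bis(benzyloxy)-4-[(tert-butyldimethylsilyl)oxy]-6-methyl-2-phenylchromane
Product: 12 (2R,4RS)-5,7-bis(benzyloxy)-6-methyl-2-phenylchroman-4-ol
Conditions: Bu4NF (1.5 equiv), THF, 0 °C → rt
Reagents that add atoms: none
Why: Fluoride-driven desilylation under non-acidic conditions, which avoids ionisation of the electron-rich C4 benzylic position and leaves the C2 ether and benzyl groups alone.

Step 9
Reactants: 12 (2R,4RS)-5,7-bis(benzyloxy)-6-methyl-2-phenylchroman-4-ol
Product: 13 (2R)-5,7-bis(benzyloxy)-6-methyl-2-phenylchroman-4-one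
Conditions: Dess–Martin periodinane (1.3 equiv), pyridine (3 equiv), CH2Cl2, 0 °C → rt
Reagents that add atoms: none
Why: Dess–Martin oxidation of a secondary benzylic alcohol converges both C4 epimers on one ketone, and the buffered, base-free medium avoids both dehydration to the flav-3-ene and retro-oxa-Michael ring opening that would racemise C2.

Step 10
Reactants: 13 (2R)-5,7-bis(benzyloxy)-6-methyl-2-phenylchroman-4-one
Product: 14 (2R)-5,7-dihydroxy-6-methyl-2-phenylchroman-4-one
Conditions: H2 (1 atm), 10% Pd/C, EtOAc/MeOH, rt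
Reagents that add atoms: none
Why: Catalytic hydrogenolysis of aryl benzyl ethers under neutral conditions, stopped after two equivalents of hydrogen because the cyclic C2–O1 ether and the aryl ketone are reduced far more slowly, so C2 should remain (R).

Step 11
Reactants: 15 syncarpic acid (2,2,4,4-tetramethylcyclohexane-1,3,5-trione); 16 3-methylbutanal
Product: 18 2,2,4,4-tetramethyl-6-(3-methylbutylidene)cyclohexane-1,3,5-trione, via piperidine Mannich base 17 (not isolated)
Conditions: piperidine (1.05 equiv), CH2Cl2, 0 °C → rt; then 1 M aq HCl, rt; used at once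
Reagents that add atoms: none
Why: Knoevenagel condensation run through the Mannich base, which prevents addition of a second trione, after which acid expels piperidine to unmask the alkylidene trione.

Step 12
Reactants: 14 (2R)-5,7-dihydroxy-6-methyl-2-phenylchroman-4-one; 18 2,2,4,4-tetramethyl-6-(3-methylbutylidene)cyclohexane-1,3,5-trione
Product: 19 (2R)-5,7-dihydroxy-8-[(1S)-1-(2-hydroxy-3,3,5,5-tetramethyl-4,6-dioxocyclohex-1-en-1-yl)-3-methylbutyl]-6-methyl-2-phenylchroman-4-one
Conditions: (R)-TRIP [(R)-3,3'-bis(2,4,6-triisopropylphenyl)-1,1'-binaphthyl-2,2'-diyl hydrogen phosphate] (10 mol%), 18 (1.2 equiv), 4 Å MS, CH2Cl2/toluene, −40 °C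
Reagents that add atoms: none
Why: Friedel–Crafts-type Michael addition under chiral Brønsted acid catalysis, in which C8 is the only free carbon of the phloroglucinol-type ring A, the acceptor has no E/Z isomers because its flanking carbonyls are equivalent, and the phosphate (P–OH bound to a trione carbonyl, P=O bound to the 7-OH) is expected to deliver the arene to the Re face of the alkylidene carbon, which gives (1'S) under catalyst control with little influence from the remote C2 centre.

**Compound list**
1 | 5-bromo-1,3-dimethoxy-2-methylbenzene | COc1cc(Br)cc(OC)c1C | starting material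
2 | 5-bromo-2-methylbenzene-1,3-diol | Cc1c(O)cc(Br)cc1O | intermediate
3 | 1,3-bis(benzyloxy)-5-bromo-2-methylbenzene | Cc1c(OCc2ccccc2)cc(Br)cc1OCc1ccccc1 | intermediate
4 | N-[2,4-bis(benzyloxy)-6-bromo-3-methylbenzylidene]-N-methylmethanaminium chloride (formed in the flask, not isolated) | C[N+](C)=Cc1c(Br)cc(OCc2ccccc2)c(C)c1OCc1ccccc1.[Cl-] | intermediate
5 | 2,4-bis(benzyloxy)-6-bromo-3-methylbenzaldehyde | Cc1c(OCc2ccccc2)cc(Br)c(C=O)c1OCc1ccccc1 | intermediate
6 | acetophenone | CC(=O)c1ccccc1 | starting material
7 | lithium 1-phenylethenolate (formed in the flask, not isolated) | [Li]OC(=C)c1ccccc1 | intermediate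
8 | (3RS)-3-[2,4-bis(benzyloxy)-6-bromo-3-methylphenyl]-3-hydroxy-1-phenylpropan-1-one (racemate) | Cc1c(OCc2ccccc2)cc(Br)c(C(O)CC(=O)c2ccccc2)c1OCc1ccccc1 | intermediate
9 | (3RS)-3-[2,4-bis(benzyloxy)-6-bromo-3-methylphenyl]-3-[(tert-butyldimethylsilyl)oxy]-1-phenylpropan-1-one (racemate) | Cc1c(OCc2ccccc2)cc(Br)c(C(O[Si](C)(C)C(C)(C)C)CC(=O)c2ccccc2)c1OCc1ccccc1 | intermediate
10 | (1R,3RS)-3-[2,4-bis(benzyloxy)-6-bromo-3-methylphenyl]-3-[(tert-butyldimethylsilyl)oxy]-1-phenylpropan-1-ol (both C3 epimers, each 1R) | Cc1c(OCc2ccccc2)cc(Br)c(C(O[Si](C)(C)C(C)(C)C)C[C@@H](O)c2ccccc2)c1OCc1ccccc1 | intermediate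
11 | (2R,4RS)-5,7-bis(benzyloxy)-4-[(tert-butyldimethylsilyl)oxy]-6-methyl-2-phenylchromane (both C4 epimers, each 2R) | Cc1c(OCc3ccccc3)c2c(cc1OCc1ccccc1)O[C@@H](c1ccccc1)CC2O[Si](C)(C)C(C)(C)C | intermediate
12 | (2R,4RS)-5,7-bis(benzyloxy)-6-methyl-2-phenylchroman-4-ol (both C4 epimers) | Cc1c(OCc3ccccc3)c2c(cc1OCc1ccccc1)O[C@@H](c1ccccc1)CC2O | intermediate
13 | (2R)-5,7-bis(benzyloxy)-6-methyl-2-phenylchroman-4-one | Cc1c(OCc3ccccc3)c2c(cc1OCc1ccccc1)O[C@@H](c1ccccc1)CC2=O | intermediate
14 | (2R)-5,7-dihydroxy-6-methyl-2-phenylchroman-4-one | Cc1c(O)c2c(cc1O)O[C@@H](c1ccccc1)CC2=O | intermediate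
15 | syncarpic acid (2,2,4,4-tetramethylcyclohexane-1,3,5-trione) | CC1(C)C(=O)CC(=O)C(C)(C)C1=O | starting material
16 | 3-methylbutanal (isovaleraldehyde) | CC(C)CC=O | starting material
17 | 3-hydroxy-4,4,6,6-tetramethyl-2-[3-methyl-1-(piperidin-1-yl)butyl]cyclohex-2-ene-1,5-dione (Mannich base, formed in the flask, not isolated) | CC(C)CC(N1CCCCC1)C1=C(O)C(C)(C)C(=O)C(C)(C)C1=O | intermediate
18 | 2,2,4,4-tetramethyl-6-(3-methylbutylidene)cyclohexane-1,3,5-trione | CC(C)CC=C1C(=O)C(C)(C)C(=O)C(C)(C)C1=O | intermediate
19 | (2R)-5,7-dihydroxy-8-[(1S)-1-(2-hydroxy-3,3,5,5-tetramethyl-4,6-dioxocyclohex-1-en-1-yl)-3-methylbutyl]-6-methyl-2-phenylchroman-4-one (CNP0249552.1) | Cc1c(O)c2c(c([C@H](CC(C)C)C3=C(O)C(C)(C)C(=O)C(C)(C)C3=O)c1O)O[C@@H](c1ccccc1)CC2=O | target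

**Totals**
Total steps: 12. Longest linear sequence: 11 (steps 1–10, then step 12); step 11 is a one-step side branch.

**Steps most likely to fail**

Step 7. β-Hydride elimination from the benzylic palladium alkoxide may outrun C–O reductive elimination, oxidising the carbinol and hydrodebrominating the arene. Reductive elimination may also simply stall on this ortho-branched, electronically neutral aryl. The fallback closes the same ring through the C2–O1 bond with inversion instead, and sets out from 9. Transfer hydrogenation with RuCl[(S,S)-TsDPEN](p-cymene) would give (1S,3RS)-3-[2,4-bis(benzyloxy)-6-bromo-3-methylphenyl]-3-[(tert-butyldimethylsilyl)oxy]-1-phenylpropan-1-ol F1. Miyaura borylation (B2pin2, PdCl2(dppf), KOAc, dioxane, 80 °C) would give the pinacol boronate F2, and NaBO3·4H2O in THF/H2O would give the phenol F3. Mitsunobu cyclisation (PPh3, DIAD, THF, 0 °C) would then displace the activated (S)-carbinol with inversion. The route is rejoined at 11 with the (2R) configuration; the bromine position still decides which ring carbon becomes C8a.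

Step 12. Facial discrimination at the alkylidene carbon may be poor, and C1' may erode through reversible retro-Michael cleavage. If a trial shows the opposite sense of induction, the mirror-image acid is used. The fallback abandons catalyst control and sets out from 14 and 18. They are combined without a chiral catalyst (CH2Cl2/THF, rt, optionally a trace of Et3N). This should give 19 together with its C1' epimer, (2R)-5,7-dihydroxy-8-[(1R)-1-(2-hydroxy-3,3,5,5-tetramethyl-4,6-dioxocyclohex-1-en-1-yl)-3-methylbutyl]-6-methyl-2-phenylchroman-4-one F4. The two are diastereomers because C2 is fixed, so they can be separated by preparative HPLC or crystallisation. The unwanted epimer is re-equilibrated under mild base and recycled, and the route is rejoined at 19.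

Step 4. The hindered, electron-rich aldolate may revert by retro-aldol cleavage or dehydrate to the chalcone before it is captured. The fallback is a Lewis-acid Mukaiyama aldol and sets out from 5 and 6. Acetophenone is converted (TMSCl, Et3N, NaI, MeCN) into trimethyl[(1-phenylethenyl)oxy]silane F5. This adds to the BF3·OEt2-activated aldehyde 5 in CH2Cl2 at −78 °C, and the adduct is held as its boron chelate until aqueous work-up. The route is rejoined at 8.

**Further compounds**
F1 | step 7 | (1S,3RS)-3-[2,4-bis(benzyloxy)-6-bromo-3-methylphenyl]-3-[(tert-butyldimethylsilyl)oxy]-1-phenylpropan-1-ol | Cc1c(OCc2ccccc2)cc(Br)c(C(O[Si](C)(C)C(C)(C)C)C[C@H](O)c2ccccc2)c1OCc1ccccc1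
F2 | step 7 | (1S,3RS)-3-[2,4-bis(benzyloxy)-3-methyl-6-(4,4,5,5-tetramethyl-1,3,2-dioxaborolan-2-yl)phenyl]-3-[(tert-butyldimethylsilyl)oxy]-1-phenylpropan-1-ol | Cc1c(OCc2ccccc2)cc(B2OC(C)(C)C(C)(C)O2)c(C(O[Si](C)(C)C(C)(C)C)C[C@H](O)c2ccccc2)c1OCc1ccccc1
F3 | step 7 | (1S,3RS)-3-[2,4-bis(benzyloxy)-6-hydroxy-3-methylphenyl]-3-[(tert-butyldimethylsilyl)oxy]-1-phenylpropan-1-ol | Cc1c(OCc2ccccc2)cc(O)c(C(O[Si](C)(C)C(C)(C)C)C[C@H](O)c2ccccc2)c1OCc1ccccc1
F4 | step 12 | (2R)-5,7-dihydroxy-8-[(1R)-1-(2-hydroxy-3,3,5,5-tetramethyl-4,6-dioxocyclohex-1-en-1-yl)-3-methylbutyl]-6-methyl-2-phenylchroman-4-one | Cc1c(O)c2c(c([C@@H](CC(C)C)C3=C(O)C(C)(C)C(=O)C(C)(C)C3=O)c1O)O[C@@H](c1ccccc1)CC2=O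
F5 | step 4 | trimethyl[(1-phenylethenyl)oxy]silane | C=C(O[Si](C)(C)C)c1ccccc1
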